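**Strategy.** The central benzene (ring A) carries carbon substituents on four neighbouring carbons: C1 (diarylmethylidene carbon), C2 (4-hydroxyphenyl), C6 (arylethynyl) and C5 (CH2OH). The remaining C3 and C4 are adjacent CH groups. Ring A is therefore cut at C1–C2 and C5–C6 into an (E,E)-1-aryl-4-(silyloxymethyl)butadiene (C2–C5) and the carbonyl-activated triple bond of an aroyl diyne (C1, C6). One intermolecular Diels–Alder reaction closes ring A with every substituent in place. The second triple bond survives as the arylethynyl group and the ketone becomes the handle for the last aryl group. Dehydrogenation, aryllithium addition and desilylation–dehydration then finish the quinone methide.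

Key step: step 9

Remark: TBS = tert-butyldimethylsilyl and Ar = 4-(tert-butyldimethylsilyloxy)phenyl; ring A is numbered as above; cycloadduct 13 is racemic and its SMILES shows one enantiomer only to fix the cis relative configuration.

Step 1
Reactants: 1 4-(tert-butyldimethylsilyloxy)benzaldehyde; 2 triethyl 4-phosphonocrotonate
Product: 4 ethyl (2E,4E)-5-[4-(tert-butyldimethylsilyloxy)phenyl]penta-2,4-dienoate, via lithiated phosphonate 3 (not isolated)
Conditions: 2, LiN(SiMe3)2 (1.05 equiv), THF, −78 °C; then 1, −78 → 0 °C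
Reagents that add atoms: none
Why: Vinylogous Horner–Wadsworth–Emmons olefination, in which the γ-carbanion of the phosphonocrotonate adds to the non-enolisable aldehyde and phosphate elimination should give the E geometry at the new C4=C5 bond while C2=C3 stays E, the aryl silyl ether being safe towards the non-nucleophilic amide base at low temperature.

Step 2
Reactants: 4 ethyl (2E,4E)-5-[4-(tert-butyldimethylsilyloxy)phenyl]penta-2,4-dienoate
Product: 5 (2E,4E)-5-[4-(tert-butyldimethylsilyloxy)phenyl]penta-2,4-dien-1-ol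
Conditions: i-Bu2AlH (2.2 equiv), CH2Cl2, −78 °C; aq. potassium sodium tartrate (KNaC4H4O6) work-up
Reagents that add atoms: none
Why: 1,2-Reduction of a conjugated ester to the allylic alcohol by an aluminium hydride, which delivers hydride only to the carbonyl carbon and leaves both E alkenes and the aryl silyl ether untouched.

Step 3
Reactants: 5 (2E,4E)-5-[4-(tert-butyldimethylsilyloxy)phenyl]penta-2,4-dien-1-ol
Product: 6 tert-butyl{4-[(1E,3E)-5-(tert-butyldimethylsilyloxy)penta-1,3-dien-1-yl]phenoxy}dimethylsilane (the diene)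
Conditions: TBSCl (1.2 equiv), imidazole (2 equiv), CH2Cl2, 0 °C → rt
Reagents that add atoms: tert-butyldimethylsilyl chloride, CC(C)(C)[Si](C)(C)Cl
Why: Imidazole-promoted silylation of a primary alcohol, run under basic conditions so that the acid-sensitive dienyl alcohol cannot ionise and so that the nucleophilic OH is masked before it meets the ynone.

Step 4
Reactants: 1 4-(tert-butyldimethylsilyloxy)benzaldehyde; 7 ethynylmagnesium bromide
Product: 8 rac-1-[4-(tert-butyldimethylsilyloxy)phenyl]prop-2-yn-1-ol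
Conditions: 7 (0.5 M in THF, 1.3 equiv), THF, 0 °C; then H2O (pH 7)
Reagents that add atoms: none
Why: 1,2-Addition of an alkynyl Grignard reagent to an aromatic aldehyde, which forms the carbinol centre as a racemate, as intended, because step 8 oxidises it away.

Step 5
Reactants: 1 4-(tert-butyldimethylsilyloxy)benzaldehyde
Product: 9 tert-butyl[4-(2,2-dibromovinyl)phenoxy]dimethylsilane
Conditions: CBr4 (2 equiv), PPh3 (2 equiv), Zn dust (2 equiv), CH2Cl2, rt; then 1, 0 °C → rt
Reagents that add atoms: carbon tetrabromide, BrC(Br)(Br)Br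
Why: Corey–Fuchs dibromoolefination (Wittig reaction of Ph3P=CBr2), with zinc taking up the bromine so that no acidic bromophosphonium salt is present to attack the silyl ether.

Step 6
Reactants: 9 tert-butyl[4-(2,2-dibromovinyl)phenoxy]dimethylsilane
Product: 10 [4-(bromoethynyl)phenoxy](tert-butyl)dimethylsilane
Conditions: NaN(SiMe3)2 (1.1 equiv), THF, −78 °C
Reagents that add atoms: none
Why: Anti E2 dehydrobromination of a 1,1-dibromoalkene, in which the amide base removes the vinylic hydrogen with the bromine trans to it and stops at the 1-bromoalkyne because it neither exchanges bromine nor finds another acidic hydrogen.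

Step 7
Reactants: 8 rac-1-[4-(tert-butyldimethylsilyloxy)phenyl]prop-2-yn-1-ol; 10 [4-(bromoethynyl)phenoxy](tert-butyl)dimethylsilane
Product: 11 rac-1,5-bis[4-(tert-butyldimethylsilyloxy)phenyl]penta-2,4-diyn-1-ol
Conditions: CuCl (10 mol%), NH2OH·HCl (20 mol%), n-BuNH2 (2 equiv), degassed CH2Cl2, 0 °C, slow addition of 10
Reagents that add atoms: none
Why: Cadiot–Chodkiewicz coupling, in which the copper acetylide of 8 couples with the bromoalkyne while hydroxylamine keeps copper monovalent and so suppresses oxidative homocoupling, the free propargylic hydroxyl and the short cold exposure of the aryl silyl ethers to the amine being tolerated.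

Step 8
Reactants: 11 rac-1,5-bis[4-(tert-butyldimethylsilyloxy)phenyl]penta-2,4-diyn-1-ol
Product: 12 1,5-bis[4-(tert-butyldimethylsilyloxy)phenyl]penta-2,4-diyn-1-one (the dienophile)
Conditions: activated MnO2 (15 equiv), CH2Cl2, rt
Reagents that add atoms: none
Why: MnO2 oxidation of a secondary alcohol that is both benzylic and propargylic, under neutral heterogeneous conditions that spare the silyl ethers and the electrophilic diynone.

Step 9
Reactants: 6 tert-butyl{4-[(1E,3E)-5-(tert-butyldimethylsilyloxy)penta-1,3-dien-1-yl]phenoxy}dimethylsilane; 12 1,5-bis[4-(tert-butyldimethylsilyloxy)phenyl]penta-2,4-diyn-1-one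
Product: 13 rac-cis-(Ar)[6-Ar-3-(TBSOCH2)-2-(Ar-ethynyl)cyclohexa-1,4-dien-1-yl]methanone (hydrogens at the two sp3 ring carbons on the same face)
Conditions: 6 (1.5 equiv), BHT (5 mol%), toluene (1 M), 120 °C, sealed tube, Ar, dark
Reagents that add atoms: none
Why: Thermal normal-electron-demand Diels–Alder reaction, in which the HOMO of the donor-substituted diene 6 and the LUMO of ynone 12 combine in a concerted, asynchronous, suprafacial (4+2) cycloaddition that forms the C1–C2 and C5–C6 bonds of ring A. The closest known reaction type is the cycloaddition of 1-arylbutadienes with acetylenic ketones, applied here to a 1,4-disubstituted diene and a conjugated diynone. The six-membered carbocycle is closed intermolecularly, both ring bonds arising in the same event, and no other ring is formed. The two new sp3 centres (C2 and C5) should be cis because both diene termini sit on E double bonds and add through one face; they are racemic and disappear in step 10. The step needs the orientation with aryl next to aroyl and reaction at the triple bond adjacent to the carbonyl: the 4-silyloxyphenyl donor places the larger HOMO coefficient on the remote CH2O-bearing terminus, which pairs with the β-carbon of the ynone (largest LUMO coefficient), and only the proximal triple bond is polarised directly by the carbonyl. The β-alkynyl group is linear and small, neutral thermal conditions spare the acid-sensitive dienyl silyl ether, and any adduct that aromatises in the flask is simply carried into step 10.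

Step 10
Reactants: 13 rac-cis-(Ar)[6-Ar-3-(TBSOCH2)-2-(Ar-ethynyl)cyclohexa-1,4-dien-1-yl]methanone
Product: 14 [4'-(TBSO)-4-(TBSOCH2)-3-(Ar-ethynyl)biphenyl-2-yl](Ar)methanone (ring A: C1 aroyl, C2 Ar, C5 CH2OTBS, C6 arylethynyl)
Conditions: DDQ (1.2 equiv), toluene, rt
Reagents that add atoms: none
Why: Dehydrogenative aromatisation by a quinone, in which DDQ abstracts hydride from a doubly allylic C–H (the one at C2 is also benzylic) and the cyclohexadienyl cation loses the second ring proton, driven by formation of the benzene and erasing both stereocentres.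

Step 11
Reactants: 14 [4'-(TBSO)-4-(TBSOCH2)-3-(Ar-ethynyl)biphenyl-2-yl](Ar)methanone; 15 (4-bromophenoxy)(tert-butyl)dimethylsilane
Product: 17 [4'-(TBSO)-4-(TBSOCH2)-3-(Ar-ethynyl)biphenyl-2-yl]bis(Ar)methanol, via aryllithium 16 (not isolated)
Conditions: 15 (3 equiv), n-BuLi (2.9 equiv), THF, −78 °C; then 14, −78 → −30 °C; H2O quench at −30 °C
Reagents that add atoms: none
Why: Bromine–lithium exchange followed by 1,2-addition of the aryllithium to a diaryl ketone that cannot enolise and whose ortho alkynyl neighbour is sterically slim, the cold quench keeping the lithium alkoxide from adding across the adjacent triple bond.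

Step 12
Reactants: 17 [4'-(TBSO)-4-(TBSOCH2)-3-(Ar-ethynyl)biphenyl-2-yl]bis(Ar)methanol
Product: 19 selaginellin, via pentahydroxy carbinol 18 (not isolated)
Conditions: Bu4NF (6 equiv), AcOH (6 equiv), THF, 0 °C → rt; then dilute aq. HCl to pH 3–4, rt, brief
Reagents that add atoms: none
Why: Fluoride-induced cleavage of all five Si–O bonds, buffered with acetic acid so that no free alkoxide can add to the alkyne, followed by acid-promoted dehydration in which the carbinol ionises to a cation stabilised by two 4-hydroxyphenyl rings and loses a phenolic proton to give the para-quinone methide (fuchsone formation).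

**Compound list**

1 | 4-(tert-butyldimethylsilyloxy)benzaldehyde | O=Cc1ccc(O[Si](C)(C)C(C)(C)C)cc1 | starting material
2 | triethyl 4-phosphonocrotonate | CCOC(=O)/C=C/CP(=O)(OCC)OCC | starting material
3 | lithiated phosphonate (γ-lithio derivative of 2) | CCOC(=O)/C=C/[CH-]P(=O)(OCC)OCC.[Li+] | intermediate
4 | ethyl (2E,4E)-5-[4-(tert-butyldimethylsilyloxy)phenyl]penta-2,4-dienoate | CCOC(=O)/C=C/C=C/c1ccc(O[Si](C)(C)C(C)(C)C)cc1 | intermediate
5 | (2E,4E)-5-[4-(tert-butyldimethylsilyloxy)phenyl]penta-2,4-dien-1-ol | OC/C=C/C=C/c1ccc(O[Si](C)(C)C(C)(C)C)cc1 | intermediate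
6 | tert-butyl{4-[(1E,3E)-5-(tert-butyldimethylsilyloxy)penta-1,3-dien-1-yl]phenoxy}dimethylsilane | CC(C)(C)[Si](C)(C)OC/C=C/C=C/c1ccc(O[Si](C)(C)C(C)(C)C)cc1 | intermediate
7 | ethynylmagnesium bromide | C#C[Mg]Br | starting material
8 | rac-1-[4-(tert-butyldimethylsilyloxy)phenyl]prop-2-yn-1-ol | C#CC(O)c1ccc(O[Si](C)(C)C(C)(C)C)cc1 | intermediate
9 | tert-butyl[4-(2,2-dibromovinyl)phenoxy]dimethylsilane | BrC(Br)=Cc1ccc(O[Si](C)(C)C(C)(C)C)cc1 | intermediate
10 | [4-(bromoethynyl)phenoxy](tert-butyl)dimethylsilane | BrC#Cc1ccc(O[Si](C)(C)C(C)(C)C)cc1 | intermediate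
11 | rac-1,5-bis[4-(tert-butyldimethylsilyloxy)phenyl]penta-2,4-diyn-1-ol | OC(C#CC#Cc1ccc(O[Si](C)(C)C(C)(C)C)cc1)c1ccc(O[Si](C)(C)C(C)(C)C)cc1 | intermediate
12 | 1,5-bis[4-(tert-butyldimethylsilyloxy)phenyl]penta-2,4-diyn-1-one | O=C(C#CC#Cc1ccc(O[Si](C)(C)C(C)(C)C)cc1)c1ccc(O[Si](C)(C)C(C)(C)C)cc1 | intermediate
13 | rac-cis-(Ar)[6-Ar-3-(TBSOCH2)-2-(Ar-ethynyl)cyclohexa-1,4-dien-1-yl]methanone | O=C(c1ccc(O[Si](C)(C)C(C)(C)C)cc1)C1=C(C#Cc2ccc(O[Si](C)(C)C(C)(C)C)cc2)[C@@H](CO[Si](C)(C)C(C)(C)C)C=C[C@H]1c1ccc(O[Si](C)(C)C(C)(C)C)cc1 | intermediate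
14 | [4'-(TBSO)-4-(TBSOCH2)-3-(Ar-ethynyl)biphenyl-2-yl](Ar)methanone | O=C(c1ccc(O[Si](C)(C)C(C)(C)C)cc1)c1c(C#Cc2ccc(O[Si](C)(C)C(C)(C)C)cc2)c(CO[Si](C)(C)C(C)(C)C)ccc1-c1ccc(O[Si](C)(C)C(C)(C)C)cc1 | intermediate
15 | (4-bromophenoxy)(tert-butyl)dimethylsilane | Brc1ccc(O[Si](C)(C)C(C)(C)C)cc1 | starting material
16 | [4-(tert-butyldimethylsilyloxy)phenyl]lithium | [Li]c1ccc(O[Si](C)(C)C(C)(C)C)cc1 | intermediate
17 | [4'-(TBSO)-4-(TBSOCH2)-3-(Ar-ethynyl)biphenyl-2-yl]bis(Ar)methanol | OC(c1ccc(O[Si](C)(C)C(C)(C)C)cc1)(c1ccc(O[Si](C)(C)C(C)(C)C)cc1)c1c(C#Cc2ccc(O[Si](C)(C)C(C)(C)C)cc2)c(CO[Si](C)(C)C(C)(C)C)ccc1-c1ccc(O[Si](C)(C)C(C)(C)C)cc1 | intermediate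
18 | [4'-hydroxy-4-(hydroxymethyl)-3-[(4-hydroxyphenyl)ethynyl]biphenyl-2-yl]bis(4-hydroxyphenyl)methanol | OCc1ccc(-c2ccc(O)cc2)c(C(O)(c2ccc(O)cc2)c2ccc(O)cc2)c1C#Cc1ccc(O)cc1 | intermediate
19 | selaginellin, 4-{[4'-hydroxy-4-(hydroxymethyl)-3-[(4-hydroxyphenyl)ethynyl]biphenyl-2-yl](4-hydroxyphenyl)methylidene}cyclohexa-2,5-dien-1-one | O=C1C=CC(=C(c2ccc(O)cc2)c2c(-c3ccc(O)cc3)ccc(CO)c2C#Cc2ccc(O)cc2)C=C1 | target

**Count and risks**

Total step count: 12. Longest linear sequence: 8 steps (steps 5, 6, 7, 8, 9, 10, 11, 12, starting from 1).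

Step 9 (most at risk). The cycloaddition may be too slow at temperatures that the diynone survives, so that the diyne oligomerises. The diene may also engage the distal triple bond, or add in the reversed orientation because its bulky aryl terminus prefers the slim alkynyl-bearing carbon. The fallback takes the arylethynyl group out of the dienophile and attaches it afterwards by cross-coupling. It sets out from 8: bromination of the terminal alkyne (NBS, AgNO3 cat., acetone, rt) should give rac-3-bromo-1-[4-(tert-butyldimethylsilyloxy)phenyl]prop-2-yn-1-ol F1. MnO2 oxidation should then give 3-bromo-1-[4-(tert-butyldimethylsilyloxy)phenyl]prop-2-yn-1-one F2, a small mono-alkyne dienophile of the 3-halopropiolate type. Cycloaddition with diene 6 (toluene, 80–110 °C) should give rac-cis-(Ar)[2-bromo-6-Ar-3-(TBSOCH2)cyclohexa-1,4-dien-1-yl]methanone F3, and DDQ the aryl bromide [3-bromo-4'-(TBSO)-4-(TBSOCH2)biphenyl-2-yl](Ar)methanone F4. The alkyne partner tert-butyl(4-ethynylphenoxy)dimethylsilane F5 is made from 9 (n-BuLi, 2.1 equiv, THF, −78 °C, then H2O). Sonogashira coupling of F4 with F5 (PdCl2(PhCN)2, [(t-Bu)3PH]BF4, CuI, i-Pr2NH, dioxane, 40 °C; the ortho ketone assists oxidative addition to zerovalent palladium) comes back to the route at 14.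

Step 11. Addition to the doubly ortho-substituted ketone may be retarded sterically, letting the aryllithium attack silicon of the aryl silyl ethers instead; the phenoxide so formed deactivates the carbonyl. The fallback builds the triaryl carbon through a benzhydryl cation, not a carbonyl addition, and corrects the oxidation level at the end. It sets out from 14: reduction (i-Bu2AlH, CH2Cl2, −78 °C) should give rac-[4'-(TBSO)-4-(TBSOCH2)-3-(Ar-ethynyl)biphenyl-2-yl](Ar)methanol F6. Acid-catalysed Friedel–Crafts alkylation of phenol at its para position (phenol 10 equiv, TsOH 5 mol%, CH2Cl2/hexafluoroisopropanol, 0 °C) should give rac-4-{[4'-(TBSO)-4-(TBSOCH2)-3-(Ar-ethynyl)biphenyl-2-yl](Ar)methyl}phenol F7. The large excess of phenol is meant to outrun closure onto the unactivated neighbouring aryl ring, and partial loss of silyl groups is harmless here. Bu4NF/AcOH (THF, rt) should then give the leuco compound 4,4'-{[4'-hydroxy-4-(hydroxymethyl)-3-[(4-hydroxyphenyl)ethynyl]biphenyl-2-yl]methylene}diphenol F8. Chloranil (1 equiv, THF, rt) abstracts the triarylmethane hydride, as in leuco-dye oxidation, and loss of a phenolic proton gives the quinone methide, coming back to the route at 19.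

Step 12. Under fluoride, the oxygen freed at the C5 CH2O group (or the carbinol oxygen) may add across the flanking C6 triple bond in a 5-exo-dig closure. The unprotected quinone methide may also degrade on prolonged contact with fluoride or acid. The fallback stages the unmasking so that the benzylic alcohol is never free in a basic medium. It sets out from 17: KHF2 (MeOH/THF, rt) should cleave only the four aryl silyl ethers, and the mildly acidic work-up should dehydrate the carbinol to 4-{[4'-hydroxy-4-(tert-butyldimethylsilyloxymethyl)-3-[(4-hydroxyphenyl)ethynyl]biphenyl-2-yl](4-hydroxyphenyl)methylidene}cyclohexa-2,5-dien-1-one F9. The remaining primary silyl ether is then hydrolysed without any basic species (AcOH/THF/H2O 3:1:1, rt), coming back to the route at 19.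

**Further compounds**

F1 | step 9 | rac-3-bromo-1-[4-(tert-butyldimethylsilyloxy)phenyl]prop-2-yn-1-ol | OC(C#CBr)c1ccc(O[Si](C)(C)C(C)(C)C)cc1
F2 | step 9 | 3-bromo-1-[4-(tert-butyldimethylsilyloxy)phenyl]prop-2-yn-1-one | O=C(C#CBr)c1ccc(O[Si](C)(C)C(C)(C)C)cc1
F3 | step 9 | rac-cis-(Ar)[2-bromo-6-Ar-3-(TBSOCH2)cyclohexa-1,4-dien-1-yl]methanone | O=C(c1ccc(O[Si](C)(C)C(C)(C)C)cc1)C1=C(Br)[C@@H](CO[Si](C)(C)C(C)(C)C)C=C[C@H]1c1ccc(O[Si](C)(C)C(C)(C)C)cc1
F4 | step 9 | [3-bromo-4'-(TBSO)-4-(TBSOCH2)biphenyl-2-yl](Ar)methanone | O=C(c1ccc(O[Si](C)(C)C(C)(C)C)cc1)c1c(Br)c(CO[Si](C)(C)C(C)(C)C)ccc1-c1ccc(O[Si](C)(C)C(C)(C)C)cc1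
F5 | step 9 | tert-butyl(4-ethynylphenoxy)dimethylsilane | C#Cc1ccc(O[Si](C)(C)C(C)(C)C)cc1
F6 | step 11 | rac-[4'-(TBSO)-4-(TBSOCH2)-3-(Ar-ethynyl)biphenyl-2-yl](Ar)methanol | OC(c1ccc(O[Si](C)(C)C(C)(C)C)cc1)c1c(C#Cc2ccc(O[Si](C)(C)C(C)(C)C)cc2)c(CO[Si](C)(C)C(C)(C)C)ccc1-c1ccc(O[Si](C)(C)C(C)(C)C)cc1
F7 | step 11 | rac-4-{[4'-(TBSO)-4-(TBSOCH2)-3-(Ar-ethynyl)biphenyl-2-yl](Ar)methyl}phenol | Oc1ccc(cc1)C(c1ccc(O[Si](C)(C)C(C)(C)C)cc1)c1c(C#Cc2ccc(O[Si](C)(C)C(C)(C)C)cc2)c(CO[Si](C)(C)C(C)(C)C)ccc1-c1ccc(O[Si](C)(C)C(C)(C)C)cc1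
F8 | step 11 | 4,4'-{[4'-hydroxy-4-(hydroxymethyl)-3-[(4-hydroxyphenyl)ethynyl]biphenyl-2-yl]methylene}diphenol | OCc1ccc(-c2ccc(O)cc2)c(C(c2ccc(O)cc2)c2ccc(O)cc2)c1C#Cc1ccc(O)cc1
F9 | step 12 | 4-{[4'-hydroxy-4-(tert-butyldimethylsilyloxymethyl)-3-[(4-hydroxyphenyl)ethynyl]biphenyl-2-yl](4-hydroxyphenyl)methylidene}cyclohexa-2,5-dien-1-one | O=C1C=CC(=C(c2ccc(O)cc2)c2c(-c3ccc(O)cc3)ccc(CO[Si](C)(C)C(C)(C)C)c2C#Cc2ccc(O)cc2)C=C1
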